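**Strategy**

The ten-membered carbocycle (C1–C10, germacrane numbering) is disconnected at C8–C9. The key step exploits that C9 is the allylic CH2 of the C1=C10(CO2Me) enoate and sits next to the C8 carbinol. A C8 aldehyde and a Morita–Baylis–Hillman acetate, C9H2=C10(CO2Me)–C1H(OAc), are joined by a SmI2 ketyl–olefin addition/β-elimination. One operation closes the ring, creates the C8 alcohol and moves the alkene to C1=C10 with the ring-cis geometry. The precursor is an open-chain α-methylene-γ-butyrolactone (C6, C7 from a chiral butenolide) bearing the formyl group on C7 and a (Z)-C4=C5 alkene linking to the acetate.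

Key step: step 13

Remarks on the chemistry:
- Germacrane numbering is used for all fragments: ring C1–C10, lactone C11–C13 on C7 with its oxygen on C6, C14 the ester carbon on C10, C15 the methyl on C4.
- Compounds 1, 10, 11 and 21 are assumed commercial.
- Compounds 12–19 are carried as both C1 epimers; C1 becomes sp2 in step 13, so its SMILES centre is left open.
- The route is a proposal; selectivities are expectations, not results.

**Route**

Step 1
Reactants: 1 (S)-5-(hydroxymethyl)furan-2(5H)-one
Product: 2 (S)-5-{[(tert-butyldimethylsilyl)oxy]methyl}furan-2(5H)-one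
Conditions: TBSCl, imidazole, CH2Cl2, 0 °C to rt
Reagents that add atoms: tert-butyldimethylsilyl chloride, CC(C)(C)[Si](C)(C)Cl
Why: Silyl ether formation at the primary alcohol; the bulky group later steers the radical in step 2 to the opposite face, and C6 is not touched.

Step 2
Reactants: 2 (S)-5-{[(tert-butyldimethylsilyl)oxy]methyl}furan-2(5H)-one
Product: 3 (4S,5S)-5-{[(tert-butyldimethylsilyl)oxy]methyl}-4-(1,3-dioxolan-2-yl)dihydrofuran-2(3H)-one
Conditions: 1,3-dioxolane (solvent), benzophenone (10 mol%), hν (350 nm), degassed, rt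
Reagents that add atoms: 1,3-dioxolane, C1COCO1
Why: Benzophenone-sensitised photochemical radical conjugate addition (hydrogen-atom transfer gives the 2-dioxolanyl radical, a masked formyl group): it adds to the β-carbon anti to the silyloxymethyl group on C6, which sets C7 trans to C6 and brings in C8 at the aldehyde oxidation level.

Step 3
Reactants: 3 (4S,5S)-5-{[(tert-butyldimethylsilyl)oxy]methyl}-4-(1,3-dioxolan-2-yl)dihydrofuran-2(3H)-one
Product: 4 (4S,5S)-4-(1,3-dioxolan-2-yl)-5-(hydroxymethyl)dihydrofuran-2(3H)-one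
Conditions: HF·pyridine, pyridine, THF, 0 °C to rt
Reagents that add atoms: none
Why: Fluoride-mediated desilylation under pyridine-buffered conditions that leave the acetal and the lactone intact.

Step 4
Reactants: 4 (4S,5S)-4-(1,3-dioxolan-2-yl)-5-(hydroxymethyl)dihydrofuran-2(3H)-one
Product: 5 (2S,3S)-3-(1,3-dioxolan-2-yl)-5-oxotetrahydrofuran-2-carbaldehyde
Conditions: Dess–Martin periodinane, NaHCO3, CH2Cl2, 0 °C to rt; used crude
Reagents that add atoms: none
Why: Dess–Martin oxidation to the aldehyde under buffered conditions; the α-acyloxy aldehyde is used at once, and the 6,7-trans arrangement is in any case the thermodynamic one.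

Step 5
Reactants: 5 (2S,3S)-3-(1,3-dioxolan-2-yl)-5-oxotetrahydrofuran-2-carbaldehyde
Product: 6 (4S,5S)-4-(1,3-dioxolan-2-yl)-5-[(Z)-2-iodoprop-1-en-1-yl]dihydrofuran-2(3H)-one
Conditions: EtPPh3I, n-BuLi, THF, rt; I2, −78 °C; NaN(SiMe3)2, −20 °C; then 5, −78 to −20 °C
Reagents that add atoms: ethyltriphenylphosphonium iodide, CC[P+](c1ccccc1)(c1ccccc1)c1ccccc1.[I-]; iodine, II
Why: Stork–Zhao-type Wittig olefination with an α-iodo ylide: the kinetically formed cis-oxaphosphetane should give the (Z)-2-iodoalkene (iodine cis to C6, methyl trans), which fixes the C4=C5 geometry once iodine is replaced by C3.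

Step 6
Reactants: 6 (4S,5S)-4-(1,3-dioxolan-2-yl)-5-[(Z)-2-iodoprop-1-en-1-yl]dihydrofuran-2(3H)-one
Product: 9 (4S,5S)-4-(1,3-dioxolan-2-yl)-5-[(Z)-2-iodoprop-1-en-1-yl]-3-methylidenedihydrofuran-2(3H)-one, via Mannich base 7 (not isolated), via trimethylammonium iodide 8 (not isolated)
Conditions: LiN(SiMe3)2, THF, −78 °C; CH2=NMe2+ I−, −78 °C to rt; MeI, rt; aq. NaHCO3, rt
Reagents that add atoms: N,N-dimethylmethyleneiminium iodide (Eschenmoser's salt), C=[N+](C)C.[I-]
Why: α-Methylenation of the lactone by enolate Mannich reaction, N-quaternisation and E1cB elimination; the kinetic base at −78 °C deprotonates only C11 and no stereocenter is changed.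

Step 7
Reactants: 10 3-[(tert-butyldimethylsilyl)oxy]propanal; 11 methyl acrylate
Product: 12 methyl 5-[(tert-butyldimethylsilyl)oxy]-3-hydroxy-2-methylidenepentanoate (racemic)
Conditions: DABCO (0.5 equiv), methyl acrylate (excess), MeOH (cat.), rt
Reagents that add atoms: none
Why: Morita–Baylis–Hillman reaction assembling C1, C9, C10 and C14; C1 is formed racemic, which is immaterial because it becomes sp2 in step 13.

Step 8
Reactants: 12 methyl 5-[(tert-butyldimethylsilyl)oxy]-3-hydroxy-2-methylidenepentanoate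
Product: 13 methyl 3-acetoxy-5-[(tert-butyldimethylsilyl)oxy]-2-methylidenepentanoate
Conditions: Ac2O, pyridine, DMAP (cat.), CH2Cl2, 0 °C
Reagents that add atoms: acetic anhydride, CC(=O)OC(C)=O
Why: O-Acetylation of the allylic alcohol turns the C1 oxygen into the leaving group for step 13; short reaction time at 0 °C avoids allylic transposition of the acetate.

Step 9
Reactants: 13 methyl 3-acetoxy-5-[(tert-butyldimethylsilyl)oxy]-2-methylidenepentanoate
Product: 14 methyl 3-acetoxy-5-hydroxy-2-methylidenepentanoate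
Conditions: HF·pyridine, pyridine, THF, 0 °C
Reagents that add atoms: none
Why: Fluoride cleavage of the primary silyl ether under buffered conditions in which the allylic acetate and the acrylate are inert.

Step 10
Reactants: 14 methyl 3-acetoxy-5-hydroxy-2-methylidenepentanoate
Product: 15 methyl 3-acetoxy-2-methylidene-5-oxopentanoate
Conditions: Dess–Martin periodinane, NaHCO3, CH2Cl2, 0 °C; used crude
Reagents that add atoms: none
Why: Dess–Martin oxidation under buffered conditions gives the β-acetoxy aldehyde, which is used at once to avoid loss of acetic acid.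

Step 11
Reactants: 9 (4S,5S)-4-(1,3-dioxolan-2-yl)-5-[(Z)-2-iodoprop-1-en-1-yl]-3-methylidenedihydrofuran-2(3H)-one; 15 methyl 3-acetoxy-2-methylidene-5-oxopentanoate
Product: 16 methyl (5S,6Z)-3-acetoxy-7-[(2R,3S)-3-(1,3-dioxolan-2-yl)-4-methylidene-5-oxooxolan-2-yl]-5-hydroxy-6-methyl-2-methylidenehept-6-enoate
Conditions: CrCl2 (4 equiv) pre-complexed with a single enantiomer of N-[2-(4-isopropyl-4,5-dihydro-1,3-oxazol-2-yl)-6-methylphenyl]methanesulfonamide and Et3N, NiCl2 (5 mol%), THF, rt; 15 in excess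
Reagents that add atoms: none
Why: Nozaki–Hiyama–Kishi coupling: the alkenyl iodide is transferred via nickel to chromium with retention of the Z geometry and adds only to the aldehyde, whose face is chosen by the chiral sulfonamide-bound chromium (reagent control; the ligand antipode that gives 3S is to be used, its sense to be checked on a model aldehyde), while C1 is carried as both epimers.

Step 12
Reactants: 16 methyl (5S,6Z)-3-acetoxy-7-[(2R,3S)-3-(1,3-dioxolan-2-yl)-4-methylidene-5-oxooxolan-2-yl]-5-hydroxy-6-methyl-2-methylidenehept-6-enoate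
Product: 18 methyl (5S,6Z)-3-acetoxy-7-[(2R,3S)-3-formyl-4-methylidene-5-oxooxolan-2-yl]-6-methyl-2-methylidene-5-[(triethylsilyl)oxy]hept-6-enoate, via collidinium salt 17 (not isolated)
Conditions: TESOTf (3 equiv), 2,4,6-collidine (4.5 equiv), CH2Cl2, −20 to 0 °C; then H2O, rt; used at once
Reagents that add atoms: triethylsilyl trifluoromethanesulfonate, CC[Si](CC)(CC)OS(=O)(=O)C(F)(F)F; water, O
Why: Silyl triflate/collidine acetal cleavage: the buffered Lewis acid opens the dioxolane to the collidinium salt 17, which water hydrolyses to the aldehyde, and the same reagent silylates the C3 hydroxyl, so protection and unmasking occur without protic acid and without epimerising C7.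

Step 13
Reactants: 18 methyl (5S,6Z)-3-acetoxy-7-[(2R,3S)-3-formyl-4-methylidene-5-oxooxolan-2-yl]-6-methyl-2-methylidene-5-[(triethylsilyl)oxy]hept-6-enoate
Product: 20 methyl (3aR,4R,6E,9S,10Z,11aR)-4-hydroxy-10-methyl-3-methylidene-2-oxo-9-[(triethylsilyl)oxy]-2,3,3a,4,5,8,9,11a-octahydrocyclodeca[b]furan-6-carboxylate, via diiodosamarium enolate 19 (not isolated)
Conditions: SmI2 (2.5 equiv), HMPA (10 equiv), THF, −78 °C, slow addition of 18 (final 0.002 M); sat. aq. NH4Cl at −78 °C
Reagents that add atoms: none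
Why: Single-electron reduction of the C8 aldehyde (the most easily reduced group at −78 °C) gives a samarium ketyl that adds in a 10-endo-trig radical cyclisation to the unsubstituted C9 terminus of the acrylate, the α-ester radical at C10 is reduced by a second SmI2 to the trivalent samarium enolate 19, and this expels the C1 acetate to give the C1=C10 enoate; the closest known reaction type is the SmI2 ketyl–olefin coupling with activated alkenes followed by β-elimination, run here as a macrocyclisation. The ten-membered carbocycle is the only ring closed, because attack at C13 of the α-methylene lactone would need a four-membered ring and attack at C10 would give a nine-membered ring with an unstabilised primary radical. The new C8 stereocenter is controlled by the adjacent C7 stereocenter: in the staggered transition state the forming C8–C9 bond lies anti to the ring bond C7–C6 and the bulky HMPA-solvated samarium alkoxide takes the position anti to the C11 branch, next to H7, which corresponds to 8R. The C1=C10 geometry (C2 cis to C9, E) should follow from elimination through the chelated samarium enolate with C2 turned away from the ester, which is also the geometry that fits the ring, so both C1 epimers converge. The step needs reduction of the aldehyde in preference to the two enoates and ring closure in preference to intermolecular coupling; low temperature, inverse slow addition at high dilution, the rigid (Z)-C4=C5 alkene and lactone, and bridging of the ketyl oxygen to the C14 carbonyl by trivalent samarium should secure these.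

Step 14
Reactants: 21 methyl (Z)-2-methylbut-2-enoate (methyl angelate)
Product: 22 (Z)-2-methylbut-2-en-1-ol
Conditions: iBu2AlH (2.2 equiv), CH2Cl2, −78 °C; aqueous Rochelle salt
Reagents that add atoms: none
Why: Hydride reduction of the ester to the allylic alcohol at low temperature, which retains the Z geometry.

Step 15
Reactants: 22 (Z)-2-methylbut-2-en-1-ol
Product: 23 [(2S,3R)-2,3-dimethyloxiran-2-yl]methanol
Conditions: Ti(OiPr)4 (10 mol%), L-(+)-diethyl tartrate (12 mol%), t-BuOOH, 4 Å molecular sieves, CH2Cl2, −20 °C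
Reagents that add atoms: tert-butyl hydroperoxide, CC(C)(C)OO
Why: Sharpless asymmetric epoxidation: syn oxygen transfer keeps the two methyl groups trans, and the L-(+)-tartrate catalyst should deliver oxygen to the face that gives the (2S,3R)-epoxy alcohol.

Step 16
Reactants: 23 [(2S,3R)-2,3-dimethyloxiran-2-yl]methanol
Product: 24 (2R,3R)-2,3-dimethyloxirane-2-carboxylic acid
Conditions: RuCl3 (2 mol%), NaIO4 (3 equiv), CCl4/MeCN/H2O, rt
Reagents that add atoms: water, O
Why: RuO4-catalysed oxidation of the primary alcohol to the acid without touching the epoxide; the C2 descriptor becomes R only through the change in priorities.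

Step 17
Reactants: 20 methyl (3aR,4R,6E,9S,10Z,11aR)-4-hydroxy-10-methyl-3-methylidene-2-oxo-9-[(triethylsilyl)oxy]-2,3,3a,4,5,8,9,11a-octahydrocyclodeca[b]furan-6-carboxylate; 24 (2R,3R)-2,3-dimethyloxirane-2-carboxylic acid
Product: 26 methyl (3aR,4R,6E,9S,10Z,11aR)-4-{[(2R,3R)-2,3-dimethyloxirane-2-carbonyl]oxy}-10-methyl-3-methylidene-2-oxo-9-[(triethylsilyl)oxy]-2,3,3a,4,5,8,9,11a-octahydrocyclodeca[b]furan-6-carboxylate, via mixed anhydride 25 (not isolated)
Conditions: 24, 2,4,6-trichlorobenzoyl chloride, Et3N, THF, rt; then 20, DMAP, toluene, rt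
Reagents that add atoms: none
Why: Yamaguchi esterification: DMAP attacks the mixed anhydride 25 at the epoxy-acyl carbonyl and transfers the acyl group to the C8 hydroxyl with retention at C8 and at both epoxide carbons, the C3 hydroxyl being silylated.

Step 18
Reactants: 26 methyl (3aR,4R,6E,9S,10Z,11aR)-4-{[(2R,3R)-2,3-dimethyloxirane-2-carbonyl]oxy}-10-methyl-3-methylidene-2-oxo-9-[(triethylsilyl)oxy]-2,3,3a,4,5,8,9,11a-octahydrocyclodeca[b]furan-6-carboxylate
Product: 27 methyl (3aR,4R,6E,9S,10Z,11aR)-4-{[(2R,3R)-2,3-dimethyloxirane-2-carbonyl]oxy}-9-hydroxy-10-methyl-3-methylidene-2-oxo-2,3,3a,4,5,8,9,11a-octahydrocyclodeca[b]furan-6-carboxylate (CNP0143679.1)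
Conditions: HF·pyridine, pyridine, THF, 0 °C
Reagents that add atoms: none
Why: Fluoride cleavage of the secondary triethylsilyl ether under pyridine-buffered conditions mild enough for the epoxy ester, the α-methylene lactone and the enoate.

**Compound list**

1 | (S)-5-(hydroxymethyl)furan-2(5H)-one | O=C1O[C@H](CO)C=C1 | starting material
2 | (S)-5-{[(tert-butyldimethylsilyl)oxy]methyl}furan-2(5H)-one | O=C1O[C@H](CO[Si](C)(C)C(C)(C)C)C=C1 | intermediate
3 | (4S,5S)-5-{[(tert-butyldimethylsilyl)oxy]methyl}-4-(1,3-dioxolan-2-yl)dihydrofuran-2(3H)-one (4,5-trans) | O=C1O[C@H](CO[Si](C)(C)C(C)(C)C)[C@@H](C2OCCO2)C1 | intermediate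
4 | (4S,5S)-4-(1,3-dioxolan-2-yl)-5-(hydroxymethyl)dihydrofuran-2(3H)-one | O=C1O[C@H](CO)[C@@H](C2OCCO2)C1 | intermediate
5 | (2S,3S)-3-(1,3-dioxolan-2-yl)-5-oxotetrahydrofuran-2-carbaldehyde | O=C1O[C@H](C=O)[C@@H](C2OCCO2)C1 | intermediate
6 | (4S,5S)-4-(1,3-dioxolan-2-yl)-5-[(Z)-2-iodoprop-1-en-1-yl]dihydrofuran-2(3H)-one | O=C1O[C@H](/C=C(/C)I)[C@@H](C2OCCO2)C1 | intermediate
7 | Mannich base: 3-[(dimethylamino)methyl] derivative of 6 (3,4-trans expected) | O=C1O[C@H](/C=C(/C)I)[C@@H](C2OCCO2)[C@@H]1CN(C)C | intermediate (not isolated)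
8 | trimethylammonium iodide of 7 | O=C1O[C@H](/C=C(/C)I)[C@@H](C2OCCO2)[C@@H]1C[N+](C)(C)C.[I-] | intermediate (not isolated)
9 | (4S,5S)-4-(1,3-dioxolan-2-yl)-5-[(Z)-2-iodoprop-1-en-1-yl]-3-methylidenedihydrofuran-2(3H)-one | O=C1O[C@H](/C=C(/C)I)[C@@H](C2OCCO2)C1=C | intermediate
10 | 3-[(tert-butyldimethylsilyl)oxy]propanal | O=CCCO[Si](C)(C)C(C)(C)C | starting material
11 | methyl acrylate | C=CC(=O)OC | starting material
12 | methyl 5-[(tert-butyldimethylsilyl)oxy]-3-hydroxy-2-methylidenepentanoate (racemic) | C=C(C(=O)OC)C(O)CCO[Si](C)(C)C(C)(C)C | intermediate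
13 | methyl 3-acetoxy-5-[(tert-butyldimethylsilyl)oxy]-2-methylidenepentanoate (racemic) | C=C(C(=O)OC)C(OC(C)=O)CCO[Si](C)(C)C(C)(C)C | intermediate
14 | methyl 3-acetoxy-5-hydroxy-2-methylidenepentanoate (racemic) | C=C(C(=O)OC)C(OC(C)=O)CCO | intermediate
15 | methyl 3-acetoxy-2-methylidene-5-oxopentanoate (racemic) | C=C(C(=O)OC)C(OC(C)=O)CC=O | intermediate
16 | methyl (5S,6Z)-3-acetoxy-7-[(2R,3S)-3-(1,3-dioxolan-2-yl)-4-methylidene-5-oxooxolan-2-yl]-5-hydroxy-6-methyl-2-methylidenehept-6-enoate (both epimers at the acetoxy carbon) | O=C1O[C@H](/C=C(/C)[C@@H](O)CC(OC(C)=O)C(=C)C(=O)OC)[C@@H](C2OCCO2)C1=C | intermediate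
17 | N-(1-alkoxyalkyl)-2,4,6-trimethylpyridinium triflate from 16: C3 triethylsilyl ether, C8 bearing the collidinium nitrogen and a 2-(triethylsilyloxy)ethoxy group | O=C1O[C@H](/C=C(/C)[C@@H](O[Si](CC)(CC)CC)CC(OC(C)=O)C(=C)C(=O)OC)[C@@H](C(OCCO[Si](CC)(CC)CC)[n+]2c(C)cc(C)cc2C)C1=C.[O-]S(=O)(=O)C(F)(F)F | intermediate (not isolated)
18 | methyl (5S,6Z)-3-acetoxy-7-[(2R,3S)-3-formyl-4-methylidene-5-oxooxolan-2-yl]-6-methyl-2-methylidene-5-[(triethylsilyl)oxy]hept-6-enoate (both epimers at the acetoxy carbon) | O=C1O[C@H](/C=C(/C)[C@@H](O[Si](CC)(CC)CC)CC(OC(C)=O)C(=C)C(=O)OC)[C@@H](C=O)C1=C | intermediate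
19 | cyclised diiodosamarium ester enolate (C10=C14) with diiodosamarium alkoxide on C8, acetate still on C1 | C=C1C(=O)O[C@@H]2/C=C(/C)[C@@H](O[Si](CC)(CC)CC)CC(OC(C)=O)C(=C(OC)O[Sm](I)I)C[C@@H](O[Sm](I)I)[C@@H]12 | intermediate (not isolated)
20 | methyl (3aR,4R,6E,9S,10Z,11aR)-4-hydroxy-10-methyl-3-methylidene-2-oxo-9-[(triethylsilyl)oxy]-2,3,3a,4,5,8,9,11a-octahydrocyclodeca[b]furan-6-carboxylate | C=C1C(=O)O[C@@H]2/C=C(/C)[C@@H](O[Si](CC)(CC)CC)C/C=C(/C(=O)OC)C[C@@H](O)[C@@H]12 | intermediate
21 | methyl (Z)-2-methylbut-2-enoate (methyl angelate) | C/C=C(/C)C(=O)OC | starting material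
22 | (Z)-2-methylbut-2-en-1-ol | C/C=C(/C)CO | intermediate
23 | [(2S,3R)-2,3-dimethyloxiran-2-yl]methanol | OC[C@]1(C)O[C@@H]1C | intermediate
24 | (2R,3R)-2,3-dimethyloxirane-2-carboxylic acid | OC(=O)[C@]1(C)O[C@@H]1C | intermediate
25 | (2R,3R)-2,3-dimethyloxirane-2-carboxylic 2,4,6-trichlorobenzoic anhydride | Clc1cc(Cl)c(C(=O)OC(=O)[C@]2(C)O[C@@H]2C)c(Cl)c1 | intermediate (not isolated)
26 | methyl (3aR,4R,6E,9S,10Z,11aR)-4-{[(2R,3R)-2,3-dimethyloxirane-2-carbonyl]oxy}-10-methyl-3-methylidene-2-oxo-9-[(triethylsilyl)oxy]-2,3,3a,4,5,8,9,11a-octahydrocyclodeca[b]furan-6-carboxylate | C=C1C(=O)O[C@@H]2/C=C(/C)[C@@H](O[Si](CC)(CC)CC)C/C=C(/C(=O)OC)C[C@@H](OC(=O)[C@]3(C)O[C@@H]3C)[C@@H]12 | intermediate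
27 | methyl (3aR,4R,6E,9S,10Z,11aR)-4-{[(2R,3R)-2,3-dimethyloxirane-2-carbonyl]oxy}-9-hydroxy-10-methyl-3-methylidene-2-oxo-2,3,3a,4,5,8,9,11a-octahydrocyclodeca[b]furan-6-carboxylate | C=C1C(=O)O[C@@H]2/C=C(/C)[C@@H](O)C/C=C(/C(=O)OC)C[C@@H](OC(=O)[C@]3(C)O[C@@H]3C)[C@@H]12 | target

**Summary**

Total step count: 18.
Longest linear sequence: 11 steps (steps 1–6, 11–13, 17, 18).

Three steps most likely to fail:

Step 13. The ketyl may add to C9 through the other staggered transition state, so that facial selectivity at C8 is poor or reversed. The fallback sets out from 18 and runs the same closure. The resulting 4S alcohol, methyl (3aR,4S,6E,9S,10Z,11aR)-4-hydroxy-10-methyl-3-methylidene-2-oxo-9-[(triethylsilyl)oxy]-2,3,3a,4,5,8,9,11a-octahydrocyclodeca[b]furan-6-carboxylate F1, is then coupled with acid 24 under Mitsunobu conditions (PPh3, DIAD, toluene, 0 °C to rt). This forms the ester with inversion at C8 and rejoins the route at 26. Any 20 formed alongside is esterified as in step 17, so both epimers converge.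

Step 11. Ligand-controlled facial selectivity in the addition to the aldehyde may be weak, giving the wrong or a mixed configuration at C3. The fallback sets out from 9 and 15, coupled with CrCl2 and NiCl2 (cat.) in DMSO without ligand. This gives 16 together with its C3 epimer, methyl (5R,6Z)-3-acetoxy-7-[(2R,3S)-3-(1,3-dioxolan-2-yl)-4-methylidene-5-oxooxolan-2-yl]-5-hydroxy-6-methyl-2-methylidenehept-6-enoate F2. The mixture is oxidised (Dess–Martin periodinane, NaHCO3, CH2Cl2) to the (Z)-enone, methyl (6Z)-3-acetoxy-7-[(2R,3S)-3-(1,3-dioxolan-2-yl)-4-methylidene-5-oxooxolan-2-yl]-6-methyl-2-methylidene-5-oxohept-6-enoate F3. CBS reduction with (R)-2-methyl-CBS-oxazaborolidine and catecholborane at −78 °C (alkenyl as the large group) should then give the 5S alcohol and rejoin the route at 16.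

Step 5. The α-iodo Wittig reaction may suffer low conversion, erosion of the alkene geometry and base-induced epimerisation of aldehyde 5. The fallback sets out from 5. Corey–Fuchs olefination (CBr4, PPh3, Zn, CH2Cl2) gives (4S,5S)-5-(2,2-dibromoethenyl)-4-(1,3-dioxolan-2-yl)dihydrofuran-2(3H)-one F4. Palladium-catalysed coupling with MeZnCl (Pd2(dba)3, tri(2-furyl)phosphine, THF) replaces selectively the bromine trans to the lactone and gives (4S,5S)-5-[(Z)-2-bromoprop-1-en-1-yl]-4-(1,3-dioxolan-2-yl)dihydrofuran-2(3H)-one F5. Copper-catalysed halogen exchange (CuI, NaI, N,N'-dimethylethylenediamine, dioxane, 110 °C) proceeds with retention and rejoins the route at 6.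

Further compounds
F1 | step 13 | methyl (3aR,4S,6E,9S,10Z,11aR)-4-hydroxy-10-methyl-3-methylidene-2-oxo-9-[(triethylsilyl)oxy]-2,3,3a,4,5,8,9,11a-octahydrocyclodeca[b]furan-6-carboxylate (C8 epimer of 20) | C=C1C(=O)O[C@@H]2/C=C(/C)[C@@H](O[Si](CC)(CC)CC)C/C=C(/C(=O)OC)C[C@H](O)[C@@H]12
F2 | step 11 | methyl (5R,6Z)-3-acetoxy-7-[(2R,3S)-3-(1,3-dioxolan-2-yl)-4-methylidene-5-oxooxolan-2-yl]-5-hydroxy-6-methyl-2-methylidenehept-6-enoate (C3 epimer of 16) | O=C1O[C@H](/C=C(/C)[C@H](O)CC(OC(C)=O)C(=C)C(=O)OC)[C@@H](C2OCCO2)C1=C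
F3 | step 11 | methyl (6Z)-3-acetoxy-7-[(2R,3S)-3-(1,3-dioxolan-2-yl)-4-methylidene-5-oxooxolan-2-yl]-6-methyl-2-methylidene-5-oxohept-6-enoate | O=C1O[C@H](/C=C(/C)C(=O)CC(OC(C)=O)C(=C)C(=O)OC)[C@@H](C2OCCO2)C1=C
F4 | step 5 | (4S,5S)-5-(2,2-dibromoethenyl)-4-(1,3-dioxolan-2-yl)dihydrofuran-2(3H)-one | O=C1O[C@H](C=C(Br)Br)[C@@H](C2OCCO2)C1
F5 | step 5 | (4S,5S)-5-[(Z)-2-bromoprop-1-en-1-yl]-4-(1,3-dioxolan-2-yl)dihydrofuran-2(3H)-one | O=C1O[C@H](/C=C(/C)Br)[C@@H](C2OCCO2)C1
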